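**Retrosynthetic overview**

1. The last C–C bonds are the two diarylmethine–ring A bonds (C6 and C8 of (+)-afzelechin), made by twofold 1,6-addition of the flavan to a p-quinone methide generated from one oxolane carbinol that is used twice, since both arms are identical in constitution and configuration.
2. Each oxolane (arm numbering: O1, C2 with the 2,4-dioxygenated aryl, C3 with the exocyclic methine, C4 with the aroyl group, C5 with the 4-oxygenated aryl) is closed at C3–C4 by a domino oxa-Michael/epoxide opening between a threo 2,3-epoxy alcohol (O1, C2, C3, methine) and a chalcone (C4, C5, aroyl).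
3. Enabling feature: C4 is α and the benzylic ether carbon C5 is β to the aroyl ketone, so O1–C5–C4–C=O is a retro-oxa-Michael unit; C3 carries a benzylic methine next to a 4-hydroxyphenyl ring that must later ionise, so C3–CH(aryl) is a latent trans-oxirane whose SN2 opening writes the 2,3-cis relation while C4 and C5 are corrected dynamically.
4. Both partners come from 2′,4′-bis(benzyloxy)acetophenone by Claisen–Schmidt condensation; the epoxy alcohol follows by Juliá–Colonna epoxidation and reagent-controlled ketone reduction.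
5. Ring order: oxirane, then oxolane (C3–C4), then attachment of two arms to the intact chroman of afzelechin; global debenzylation is last.

Key step: step 5

Remark on the chemistry: (+)-afzelechin (2R,3S) and poly-D-leucine are taken as purchasable; the flavan-3-ol unit in the target is exactly this 2,3-trans compound.

**Route**

Step 1
Reactants: 1 1-[2,4-bis(benzyloxy)phenyl]ethan-1-one; 2 4-(benzyloxy)benzaldehyde
Product: 3 (E)-1-[2,4-bis(benzyloxy)phenyl]-3-[4-(benzyloxy)phenyl]prop-2-en-1-one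
Conditions: KOH (aq. 50%), EtOH, rt
Reagents that add atoms: none
Why: Claisen–Schmidt (crossed aldol) condensation, in which the methyl ketone enolate adds to the non-enolisable aldehyde and E1cB dehydration gives the (E)-chalcone; no stereocentre is formed.

Step 2
Reactants: 1 1-[2,4-bis(benzyloxy)phenyl]ethan-1-one; 4 4-(prop-2-en-1-yloxy)benzaldehyde
Product: 5 (E)-1-[2,4-bis(benzyloxy)phenyl]-3-[4-(prop-2-en-1-yloxy)phenyl]prop-2-en-1-one
Conditions: KOH (aq. 50%), EtOH, rt
Reagents that add atoms: none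
Why: Claisen–Schmidt condensation as in step 1; the allyl ether marks the one phenol that must be freed selectively later.

Step 3
Reactants: 5 (E)-1-[2,4-bis(benzyloxy)phenyl]-3-[4-(prop-2-en-1-yloxy)phenyl]prop-2-en-1-one
Product: 6 [2,4-bis(benzyloxy)phenyl]{(2S,3R)-3-[4-(prop-2-en-1-yloxy)phenyl]oxiran-2-yl}methanone
Conditions: poly-D-leucine, urea·H2O2, DBU, THF, rt
Reagents that add atoms: hydrogen peroxide (used as its urea adduct), OO
Why: Juliá–Colonna epoxidation (Weitz–Scheffer nucleophilic epoxidation inside the polypeptide helix), which should give the trans-oxirane as the (2S,3R) enantiomer with the D-polypeptide, as precedented for 2′-O-protected chalcones; the allyl and benzyl ethers are inert to the nucleophilic oxidant.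

Step 4
Reactants: 6 [2,4-bis(benzyloxy)phenyl]{(2S,3R)-3-[4-(prop-2-en-1-yloxy)phenyl]oxiran-2-yl}methanone
Product: 7 (S)-[2,4-bis(benzyloxy)phenyl]{(2R,3R)-3-[4-(prop-2-en-1-yloxy)phenyl]oxiran-2-yl}methanol (threo)
Conditions: RuCl[(R,R)-TsDPEN](p-cymene) (2 mol%), HCO2Na, H2O/THF, 30 °C
Reagents that add atoms: none
Why: Noyori asymmetric transfer hydrogenation of an aryl ketone, in which the (R,R)-TsDPEN ruthenium hydride recognises the aryl group and should deliver hydride to the face that gives the (S)-carbinol (threo epoxy alcohol) by reagent control, needed because chelation/Felkin-type reduction of trans-α,β-epoxy ketones normally favours the erythro isomer; neutral aqueous formate spares the acid-sensitive aryl oxirane.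

Step 5
Reactants: 7 (S)-[2,4-bis(benzyloxy)phenyl]{(2R,3R)-3-[4-(prop-2-en-1-yloxy)phenyl]oxiran-2-yl}methanol; 3 (E)-1-[2,4-bis(benzyloxy)phenyl]-3-[4-(benzyloxy)phenyl]prop-2-en-1-one
Product: 9 (S)-{(2R,3R,4S,5S)-4-[2,4-bis(benzyloxy)benzoyl]-2-[2,4-bis(benzyloxy)phenyl]-5-[4-(benzyloxy)phenyl]oxolan-3-yl}[4-(prop-2-en-1-yloxy)phenyl]methanol, via oxa-Michael enolate 8 (not isolated)
Conditions: KOtBu (0.2 equiv), THF (0.02 M), −20 °C → rt, 3 (1.05 equiv) added over 6 h; then AcOH
Reagents that add atoms: none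
Why: Proposed new method: the potassium alkoxide of 7 adds reversibly to C-β of chalcone 3 (oxa-Michael) to give enolate 8 as an interconverting pair of epimers at the new benzylic ether carbon, and the enolate carbon then attacks the proximal oxirane carbon intramolecularly and irreversibly to form the C3–C4 bond, the closest known reaction types being Michael-initiated ring closure and the Stork-type intramolecular alkylation of enolates by epoxides. The oxolane closes in the 5-exo-tet mode, which under purely basic conditions should be preferred over 6-endo attack at the benzylic oxirane carbon because only the exo path allows collinear SN2 geometry. C3 is set stereospecifically by inversion at the oxirane carbon, so the threo relation of 7 becomes the contra-thermodynamic 2,3-cis relation, while C2 is carried over from 7 and the carbinol carbon keeps the oxirane configuration. C4 remains α to the ketone and should equilibrate through the enolate to the arrangement trans to both neighbours, and C5 is set under Curtin–Hammett conditions because retro-oxa-Michael interconverts the epimers of 8 and the transition state with both aryl groups pseudo-equatorial (2,5-cis, 4,5-trans) should be lower. The step needs chemoselectivity for cyclisation over Payne migration of the epoxy alkoxide and over Michael addition of 8 to a second enone; substoichiometric base, slow addition of 3 and high dilution keep free alkoxide and free enone low, and the enolate being about five pKa units less basic than the alkoxide holds the equilibrium on the adduct side.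

Step 6
Reactants: 9 (S)-{(2R,3R,4S,5S)-4-[2,4-bis(benzyloxy)benzoyl]-2-[2,4-bis(benzyloxy)phenyl]-5-[4-(benzyloxy)phenyl]oxolan-3-yl}[4-(prop-2-en-1-yloxy)phenyl]methanol
Product: 10 4-[(S)-{(2R,3R,4S,5S)-4-[2,4-bis(benzyloxy)benzoyl]-2-[2,4-bis(benzyloxy)phenyl]-5-[4-(benzyloxy)phenyl]oxolan-3-yl}(hydroxy)methyl]phenol
Conditions: Pd(PPh3)4 (5 mol%), morpholine, THF, rt
Reagents that add atoms: none
Why: Tsuji–Trost-type deallylation, in which the zerovalent palladium complex ionises the aryl allyl ether to a π-allyl species that morpholine intercepts, freeing only the phenol para to the carbinol while benzyl ethers, ketone and oxolane are untouched; no stereocentre is affected.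

Step 7
Reactants: 10 4-[(S)-{(2R,3R,4S,5S)-4-[2,4-bis(benzyloxy)benzoyl]-2-[2,4-bis(benzyloxy)phenyl]-5-[4-(benzyloxy)phenyl]oxolan-3-yl}(hydroxy)methyl]phenol (2.4 equiv); 11 (+)-afzelechin
Product: 13 (2R,3S)-6,8-bis[(S)-{(2R,3S,4S,5S)-4-[2,4-bis(benzyloxy)benzoyl]-2-[2,4-bis(benzyloxy)phenyl]-5-[4-(benzyloxy)phenyl]oxolan-3-yl}(4-hydroxyphenyl)methyl]-2-(4-hydroxyphenyl)chromane-3,5,7-triol, via quinone methide 12 (not isolated)
Conditions: TRIP (chiral BINOL phosphoric acid, 10 mol%), 4 Å MS, CH2Cl2/EtOAc, rt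
Reagents that add atoms: none
Why: The chiral phosphoric acid dehydrates the p-hydroxybenzylic alcohol of 10 to p-quinone methide 12 and, hydrogen-bonded to both partners, should deliver the phloroglucinol-type ring A of afzelechin (C8, then C6) to the methide carbon in a 1,6-conjugate (vinylogous Friedel–Crafts) addition, with the (S) configuration of each new diarylmethine set by the catalyst together with the adjacent C3 stereocentre (the catalyst enantiomer is the one that reinforces this face), while the O-benzylated aryl ethers at C2 and C5 should not ionise under this weak acid.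

Step 8
Reactants: 13 (2R,3S)-6,8-bis[(S)-{(2R,3S,4S,5S)-4-[2,4-bis(benzyloxy)benzoyl]-2-[2,4-bis(benzyloxy)phenyl]-5-[4-(benzyloxy)phenyl]oxolan-3-yl}(4-hydroxyphenyl)methyl]-2-(4-hydroxyphenyl)chromane-3,5,7-triol
Product: 14 (2R,3S)-6,8-bis[(S)-{(2R,3S,4S,5S)-4-(2,4-dihydroxybenzoyl)-2-(2,4-dihydroxyphenyl)-5-(4-hydroxyphenyl)oxolan-3-yl}(4-hydroxyphenyl)methyl]-2-(4-hydroxyphenyl)chromane-3,5,7-triol (CNP0225367.3)
Conditions: H2 (1 atm), Pd(OH)2/C, EtOAc/MeOH, rt
Reagents that add atoms: none
Why: Hydrogenolysis of the ten O-benzyl groups over Pearlman's catalyst Pd(OH)2/C under neutral conditions, as practised in proanthocyanidin and 2,5-diaryloxolane lignan syntheses where cyclic benzylic ethers, diarylmethines and hydroxyaryl ketones survive; no stereocentre is touched.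

**Compound list**

1 | 1-[2,4-bis(benzyloxy)phenyl]ethan-1-one | CC(=O)c1ccc(OCc2ccccc2)cc1OCc1ccccc1 | starting material
2 | 4-(benzyloxy)benzaldehyde | O=Cc1ccc(OCc2ccccc2)cc1 | starting material
3 | (E)-1-[2,4-bis(benzyloxy)phenyl]-3-[4-(benzyloxy)phenyl]prop-2-en-1-one | O=C(/C=C/c1ccc(OCc2ccccc2)cc1)c1ccc(OCc2ccccc2)cc1OCc1ccccc1 | intermediate
4 | 4-(prop-2-en-1-yloxy)benzaldehyde | O=Cc1ccc(OCC=C)cc1 | starting material
5 | (E)-1-[2,4-bis(benzyloxy)phenyl]-3-[4-(prop-2-en-1-yloxy)phenyl]prop-2-en-1-one | O=C(/C=C/c1ccc(OCC=C)cc1)c1ccc(OCc2ccccc2)cc1OCc1ccccc1 | intermediate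
6 | [2,4-bis(benzyloxy)phenyl]{(2S,3R)-3-[4-(prop-2-en-1-yloxy)phenyl]oxiran-2-yl}methanone | O=C(c1ccc(OCc2ccccc2)cc1OCc1ccccc1)[C@H]1O[C@@H]1c1ccc(OCC=C)cc1 | intermediate
7 | (S)-[2,4-bis(benzyloxy)phenyl]{(2R,3R)-3-[4-(prop-2-en-1-yloxy)phenyl]oxiran-2-yl}methanol (threo) | O[C@@H](c1ccc(OCc2ccccc2)cc1OCc1ccccc1)[C@H]1O[C@@H]1c1ccc(OCC=C)cc1 | intermediate
8 | potassium 1-[2,4-bis(benzyloxy)phenyl]-3-[4-(benzyloxy)phenyl]-3-{(S)-[2,4-bis(benzyloxy)phenyl][(2S,3R)-3-[4-(prop-2-en-1-yloxy)phenyl]oxiran-2-yl]methoxy}prop-1-en-1-olate (both epimers at C3 of the chain, interconverting) | [K+].[O-]C(=CC(c1ccc(OCc2ccccc2)cc1)O[C@@H](c1ccc(OCc2ccccc2)cc1OCc1ccccc1)[C@H]1O[C@@H]1c1ccc(OCC=C)cc1)c1ccc(OCc2ccccc2)cc1OCc1ccccc1 | intermediate (not isolated)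
9 | (S)-{(2R,3R,4S,5S)-4-[2,4-bis(benzyloxy)benzoyl]-2-[2,4-bis(benzyloxy)phenyl]-5-[4-(benzyloxy)phenyl]oxolan-3-yl}[4-(prop-2-en-1-yloxy)phenyl]methanol | O=C(c1ccc(OCc2ccccc2)cc1OCc1ccccc1)[C@H]1[C@H]([C@@H](c2ccc(OCC=C)cc2)O)[C@H](c2ccc(OCc3ccccc3)cc2OCc2ccccc2)O[C@@H]1c1ccc(OCc2ccccc2)cc1 | intermediate
10 | 4-[(S)-{(2R,3R,4S,5S)-4-[2,4-bis(benzyloxy)benzoyl]-2-[2,4-bis(benzyloxy)phenyl]-5-[4-(benzyloxy)phenyl]oxolan-3-yl}(hydroxy)methyl]phenol | O=C(c1ccc(OCc2ccccc2)cc1OCc1ccccc1)[C@H]1[C@H]([C@@H](c2ccc(O)cc2)O)[C@H](c2ccc(OCc3ccccc3)cc2OCc2ccccc2)O[C@@H]1c1ccc(OCc2ccccc2)cc1 | intermediate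
11 | (+)-afzelechin, (2R,3S)-2-(4-hydroxyphenyl)chromane-3,5,7-triol | Oc1cc(O)c2c(c1)O[C@H](c1ccc(O)cc1)[C@@H](O)C2 | starting material
12 | 4-({(2R,3S,4S,5S)-4-[2,4-bis(benzyloxy)benzoyl]-2-[2,4-bis(benzyloxy)phenyl]-5-[4-(benzyloxy)phenyl]oxolan-3-yl}methylidene)cyclohexa-2,5-dien-1-one | O=C(c1ccc(OCc2ccccc2)cc1OCc1ccccc1)[C@H]1[C@H](C=C2C=CC(=O)C=C2)[C@H](c2ccc(OCc3ccccc3)cc2OCc2ccccc2)O[C@@H]1c1ccc(OCc2ccccc2)cc1 | intermediate (not isolated)
13 | (2R,3S)-6,8-bis[(S)-{(2R,3S,4S,5S)-4-[2,4-bis(benzyloxy)benzoyl]-2-[2,4-bis(benzyloxy)phenyl]-5-[4-(benzyloxy)phenyl]oxolan-3-yl}(4-hydroxyphenyl)methyl]-2-(4-hydroxyphenyl)chromane-3,5,7-triol | O=C(c1ccc(OCc6ccccc6)cc1OCc6ccccc6)[C@H]1[C@H]([C@@H](c2ccc(O)cc2)c2c(O)c3c(c([C@H](c4ccc(O)cc4)[C@H]4[C@H](C(=O)c5ccc(OCc6ccccc6)cc5OCc6ccccc6)[C@@H](c5ccc(OCc6ccccc6)cc5)O[C@H]4c4ccc(OCc6ccccc6)cc4OCc6ccccc6)c2O)O[C@H](c2ccc(O)cc2)[C@@H](O)C3)[C@H](c2ccc(OCc6ccccc6)cc2OCc6ccccc6)O[C@@H]1c1ccc(OCc6ccccc6)cc1 | intermediate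
14 | (2R,3S)-6,8-bis[(S)-{(2R,3S,4S,5S)-4-(2,4-dihydroxybenzoyl)-2-(2,4-dihydroxyphenyl)-5-(4-hydroxyphenyl)oxolan-3-yl}(4-hydroxyphenyl)methyl]-2-(4-hydroxyphenyl)chromane-3,5,7-triol (CNP0225367.3) | O=C(c1ccc(O)cc1O)[C@H]1[C@H]([C@@H](c2ccc(O)cc2)c2c(O)c3c(c([C@H](c4ccc(O)cc4)[C@H]4[C@H](C(=O)c5ccc(O)cc5O)[C@@H](c5ccc(O)cc5)O[C@H]4c4ccc(O)cc4O)c2O)O[C@H](c2ccc(O)cc2)[C@@H](O)C3)[C@H](c2ccc(O)cc2O)O[C@@H]1c1ccc(O)cc1 | target

**Step count and risks**

Total step count: 8. Longest linear sequence: 7 steps (steps 2 to 8, from compound 1).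

Steps most likely to fail:

Step 5 (proposed new method). What may go wrong: migration of the oxirane along the chain (Payne rearrangement) before the oxa-Michael event, fragmentation of the adduct back to alcohol and enone, oligomerisation by Michael addition of the enolate to a second enone, and endo opening at the benzylic oxirane carbon. The fallback sets out from 7 and 3 and returns at 9, and separates the two events with known chemistry. Oxa-Michael addition of 7 to 3 under Brønsted-base catalysis by an N-heterocyclic carbene (IMes, LiCl, toluene, rt) gives the isolated β-alkoxy ketone 1-[2,4-bis(benzyloxy)phenyl]-3-[4-(benzyloxy)phenyl]-3-{(S)-[2,4-bis(benzyloxy)phenyl][(2S,3R)-3-[4-(prop-2-en-1-yloxy)phenyl]oxiran-2-yl]methoxy}propan-1-one F1 as two separable epimers. Each epimer is then closed as its preformed potassium enolate in a Stork-type intramolecular epoxide alkylation (KHMDS 1.1 equiv, toluene, −78 → 0 °C, no free enone present), and C4 is finally equilibrated with DBU to reach 9.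

Step 7. What may go wrong: poor facial selectivity at the two new diarylmethine carbons when the catalyst and the adjacent C3 stereocentre pull in opposite directions, incomplete second alkylation at the more hindered C6, and loss of the C3 configuration through tautomerisation of the quinone methide to the styrene. The fallback sets out from 10 and 11 and returns at 13, and makes the union iterative and thermodynamically correctable. One equivalent of 10 with excess 11 gives the mono-adduct (2R,3S)-8-[(S)-{(2R,3S,4S,5S)-4-[2,4-bis(benzyloxy)benzoyl]-2-[2,4-bis(benzyloxy)phenyl]-5-[4-(benzyloxy)phenyl]oxolan-3-yl}(4-hydroxyphenyl)methyl]-2-(4-hydroxyphenyl)chromane-3,5,7-triol F2, whose methine epimers are separated at this smaller stage. The second arm is then introduced at C6, with the catalyst enantiomer chosen independently, to reach 13. Unwanted epimers from either stage are recycled with dilute protic acid, which reversibly cleaves the benzylic bond to ring A (the lability known from interflavan bonds) and returns 12 and the flavan.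

Step 4. What may go wrong: poor diastereofacial control because the catalyst preference opposes the chelation/Felkin preference of the epoxy ketone, and opening of the electron-rich benzylic oxirane during reduction. The fallback sets out from 6 and returns at 7, and uses substrate control followed by inversion. Chelation-controlled reduction with Zn(BH4)2 (Et2O, −20 °C) should give the erythro alcohol (R)-[2,4-bis(benzyloxy)phenyl]{(2R,3R)-3-[4-(prop-2-en-1-yloxy)phenyl]oxiran-2-yl}methanol F3. Mitsunobu inversion (4-nitrobenzoic acid, PPh3, DIAD, THF, 0 °C) gives (S)-[2,4-bis(benzyloxy)phenyl]{(2S,3R)-3-[4-(prop-2-en-1-yloxy)phenyl]oxiran-2-yl}methyl 4-nitrobenzoate F4, and brief methanolysis (K2CO3, MeOH, 0 °C) releases 7.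

Further compounds
F1 | step 5 | 1-[2,4-bis(benzyloxy)phenyl]-3-[4-(benzyloxy)phenyl]-3-{(S)-[2,4-bis(benzyloxy)phenyl][(2S,3R)-3-[4-(prop-2-en-1-yloxy)phenyl]oxiran-2-yl]methoxy}propan-1-one (epimers at C3 of the chain) | O=C(CC(c1ccc(OCc2ccccc2)cc1)O[C@@H](c1ccc(OCc2ccccc2)cc1OCc1ccccc1)[C@H]1O[C@@H]1c1ccc(OCC=C)cc1)c1ccc(OCc2ccccc2)cc1OCc1ccccc1
F2 | step 7 | (2R,3S)-8-[(S)-{(2R,3S,4S,5S)-4-[2,4-bis(benzyloxy)benzoyl]-2-[2,4-bis(benzyloxy)phenyl]-5-[4-(benzyloxy)phenyl]oxolan-3-yl}(4-hydroxyphenyl)methyl]-2-(4-hydroxyphenyl)chromane-3,5,7-triol | Oc1cc(O)c2c(c1[C@H](c1ccc(O)cc1)[C@H]1[C@H](C(=O)c3ccc(OCc4ccccc4)cc3OCc3ccccc3)[C@@H](c3ccc(OCc4ccccc4)cc3)O[C@H]1c1ccc(OCc3ccccc3)cc1OCc1ccccc1)O[C@H](c1ccc(O)cc1)[C@@H](O)C2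
F3 | step 4 | (R)-[2,4-bis(benzyloxy)phenyl]{(2R,3R)-3-[4-(prop-2-en-1-yloxy)phenyl]oxiran-2-yl}methanol (erythro) | O[C@H](c1ccc(OCc2ccccc2)cc1OCc1ccccc1)[C@H]1O[C@@H]1c1ccc(OCC=C)cc1
F4 | step 4 | (S)-[2,4-bis(benzyloxy)phenyl]{(2S,3R)-3-[4-(prop-2-en-1-yloxy)phenyl]oxiran-2-yl}methyl 4-nitrobenzoate | O=C(O[C@@H](c1ccc(OCc2ccccc2)cc1OCc1ccccc1)[C@H]1O[C@@H]1c1ccc(OCC=C)cc1)c1ccc(cc1)[N+](=O)[O-]
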